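**Retrosynthetic overview** (flavanone numbering O1, C2–C4, C4a, C5–C8, C8a; primed locants for ring A of the chalcone)
- The 2S flavanone is opened at O1–C2 (retro-oxa-Michael) to the 2'-hydroxychalcone, so ring C is closed last and C2 is set by a chiral catalyst.
- The strategy rests on ring A: a resorcinol with oxygens on C7 and C8a, prenyl groups on C6 and C8, and an unsubstituted C5 beside the acyl-bearing C4a. This is the pattern left by a 1,1,3-trioxygenated diene and a terminal ynone, so ring A is cut at C5–C6 and C4a–C8a (retro-[4+2] with methanol added back).
- The diene carries both prenyl groups from two enolate alkylations of methyl acetoacetate followed by double enol silylation; the dienophile is the enynone made from 4-methoxycinnamaldehyde and an ethynyl Grignard reagent.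
- Order of ring formation: ring B is purchased, ring A is built de novo by cycloaddition and aromatization, ring C is closed by asymmetric oxa-Michael addition.

Key step: step 7

Assumption: the enol double-bond geometries of 7, 8 and 9 are left undefined because these carbons become aromatic in step 7, and the quinidine-derived thiourea of step 8 is taken to be the pseudoenantiomer that delivers 2S; if the opposite sense is found, the quinine-derived pseudoenantiomer replaces it.

**Route**

Step 1
Reactants: 1 methyl acetoacetate; 2 prenyl bromide
Product: 4 methyl 7-methyl-3-oxooct-6-enoate, via acetoacetate dianion 3 (not isolated)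
Conditions: NaH, THF, 0 °C; n-BuLi, 0 °C; then 2, 0 → 20 °C; dilute aq HCl
Reagents that add atoms: none
Why: Acetoacetate dianion γ-alkylation, in which the terminal carbanion of the dianion is by far the most nucleophilic site and should take up the allylic bromide by SN2 at C4 only.

Step 2
Reactants: 4 methyl 7-methyl-3-oxooct-6-enoate; 2 prenyl bromide
Product: 6 methyl 7-methyl-2-(3-methylbut-2-en-1-yl)-3-oxooct-6-enoate (racemic), via sodium keto ester enolate 5 (not isolated)
Conditions: NaH, THF, 0 °C; then 2 (0.95 equiv), 0 → 20 °C
Reagents that add atoms: none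
Why: Classical acetoacetic ester C-alkylation of the stabilized sodium enolate with a reactive allylic bromide, a slight deficit of bromide limiting double alkylation.

Step 3
Reactants: 6 methyl 7-methyl-2-(3-methylbut-2-en-1-yl)-3-oxooct-6-enoate
Product: 7 methyl 7-methyl-2-(3-methylbut-2-en-1-yl)-3-(trimethylsilyloxy)octa-2,6-dienoate
Conditions: Me3SiCl, Et3N, PhMe, 20 °C; filtration under argon
Reagents that add atoms: chlorotrimethylsilane, C[Si](C)(C)Cl
Why: Soft enolization and O-silylation of the β-keto ester gives the conjugated 3-silyloxy enoate, the standard first stage of 1-alkoxy-1,3-bis(silyloxy)diene preparation.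

Step 4
Reactants: 7 methyl 7-methyl-2-(3-methylbut-2-en-1-yl)-3-(trimethylsilyloxy)octa-2,6-dienoate
Product: 9 1-methoxy-2,4-bis(3-methylbut-2-en-1-yl)-1,3-bis(trimethylsilyloxy)buta-1,3-diene, via lithium dienolate 8 (not isolated)
Conditions: LiN(iPr)2, THF, −78 °C; then Me3SiCl, −78 → 20 °C; hexane, filtration, used crude
Reagents that add atoms: chlorotrimethylsilane, C[Si](C)(C)Cl
Why: Kinetic γ-deprotonation of the β-silyloxy enoate gives the vinylogous ester dienolate, which is silylated on oxygen to the ketene silyl acetal, as established for 2- and 4-alkyl dienes of this class.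

Step 5
Reactants: 10 (E)-4-methoxycinnamaldehyde; 11 ethynylmagnesium bromide
Product: 13 (E)-1-(4-methoxyphenyl)pent-1-en-4-yn-3-ol (racemic), via bromomagnesium alkoxide 12 (not isolated)
Conditions: THF, 0 → 20 °C; sat. aq NH4Cl
Reagents that add atoms: none
Why: Grignard 1,2-addition of the hard acetylide to the enal carbonyl; the carbinol stereocenter is formed racemic and is removed in step 6.

Step 6
Reactants: 13 (E)-1-(4-methoxyphenyl)pent-1-en-4-yn-3-ol
Product: 14 (E)-1-(4-methoxyphenyl)pent-1-en-4-yn-3-one
Conditions: MnO2 (activated, excess), CH2Cl2, 20 °C; used promptly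
Reagents that add atoms: none
Why: MnO2 oxidation of a secondary alcohol that is both allylic and propargylic should proceed under neutral conditions without touching the alkene or the terminal alkyne.

Step 7
Reactants: 9 1-methoxy-2,4-bis(3-methylbut-2-en-1-yl)-1,3-bis(trimethylsilyloxy)buta-1,3-diene; 14 (E)-1-(4-methoxyphenyl)pent-1-en-4-yn-3-one
Product: 17 (E)-2',4'-dihydroxy-4-methoxy-3',5'-diprenylchalcone, via cyclohexa-1,4-diene cycloadduct 15 (not isolated), via chalcone bis(trimethylsilyl) ether 16 (not isolated)
Conditions: 9 (1.5 equiv), PhMe, 0 → 25 °C; then 1 M aq HCl, THF, 0 °C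
Reagents that add atoms: none
Why: The electron-rich ketene acetal diene and the electron-poor terminal ynone should combine in a strongly polarized, asynchronous Diels–Alder [4+2] cycloaddition (at the limit a Mukaiyama–Michael addition followed by ring closure, which gives the same connectivity), the nucleophilic C4 terminus of the diene bonding to the alkyne β-carbon (the C5–C6 bond) and the acetal carbon to the α-carbon (the C4a–C8a bond). Cycloadduct 15 aromatizes by loss of methanol from the mixed silyl methyl acetal carbon and the doubly allylic C–H, and cold dilute acid hydrolyses the aryl silyl ethers of 16 to the resorcinol. The closest known reaction type is the cycloaddition–aromatization of 1-alkoxy-1,3-bis(silyloxy)dienes with acetylenic ketones and esters to give acyl resorcinols. Ring A is closed by the intermolecular [4+2] cycloaddition itself, both ring bonds forming in one operation, and no stereocenter survives because the two sp3 ring carbons of 15 become aromatic. The step needs regioselectivity, secured by matching the ketene acetal polarity to the ynone, and chemoselectivity for the alkyne over the styryl alkene and the carbonyl, secured by the unhindered sp-hybridized acceptor, the deactivating donor aryl group on the alkene and the absence of any Lewis acid.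

Step 8
Reactants: 17 (E)-2',4'-dihydroxy-4-methoxy-3',5'-diprenylchalcone
Product: 18 (2S)-7-hydroxy-2-(4-methoxyphenyl)-6,8-bis(3-methylbut-2-en-1-yl)chroman-4-one, the target flavanone
Conditions: 1-[3,5-bis(trifluoromethyl)phenyl]-3-[(8R,9R)-6'-methoxycinchonan-9-yl]thiourea (quinidine-derived, 20 mol %), PhMe, 0 → 25 °C
Reagents that add atoms: none
Why: Asymmetric intramolecular oxa-Michael addition (chalcone to flavanone isomerization) in which the thiourea hydrogen-bonds the enone carbonyl and the quinuclidine nitrogen activates the 2'-hydroxyl, so that the phenol oxygen adds to one enantiotopic face of the β-carbon and C2 is set as S under catalyst control, the aprotic medium and low temperature limiting reversible ring opening.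

**Compound list**
1 | methyl acetoacetate | COC(=O)CC(C)=O | starting material
2 | prenyl bromide (1-bromo-3-methylbut-2-ene) | CC(C)=CCBr | starting material
3 | acetoacetate dianion, sodium lithium salt | C=C([O-])C=C([O-])OC.[Na+].[Li+] | intermediate
4 | methyl 7-methyl-3-oxooct-6-enoate | COC(=O)CC(=O)CCC=C(C)C | intermediate
5 | sodium enolate of methyl 7-methyl-3-oxooct-6-enoate | COC(=O)C=C([O-])CCC=C(C)C.[Na+] | intermediate
6 | methyl 7-methyl-2-(3-methylbut-2-en-1-yl)-3-oxooct-6-enoate (racemic) | COC(=O)C(CC=C(C)C)C(=O)CCC=C(C)C | intermediate
7 | methyl 7-methyl-2-(3-methylbut-2-en-1-yl)-3-(trimethylsilyloxy)octa-2,6-dienoate | COC(=O)C(CC=C(C)C)=C(O[Si](C)(C)C)CCC=C(C)C | intermediate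
8 | lithium dienolate of 7 | COC([O-])=C(CC=C(C)C)C(O[Si](C)(C)C)=CCC=C(C)C.[Li+] | intermediate
9 | 1-methoxy-2,4-bis(3-methylbut-2-en-1-yl)-1,3-bis(trimethylsilyloxy)buta-1,3-diene | COC(O[Si](C)(C)C)=C(CC=C(C)C)C(O[Si](C)(C)C)=CCC=C(C)C | intermediate
10 | (E)-4-methoxycinnamaldehyde | COc1ccc(/C=C/C=O)cc1 | starting material
11 | ethynylmagnesium bromide | C#C[Mg]Br | starting material
12 | bromomagnesium alkoxide of 13 | C#CC(O[Mg]Br)/C=C/c1ccc(OC)cc1 | intermediate
13 | (E)-1-(4-methoxyphenyl)pent-1-en-4-yn-3-ol (racemic) | C#CC(O)/C=C/c1ccc(OC)cc1 | intermediate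
14 | (E)-1-(4-methoxyphenyl)pent-1-en-4-yn-3-one | C#CC(=O)/C=C/c1ccc(OC)cc1 | intermediate
15 | cyclohexa-1,4-diene cycloadduct (6-methoxy-1,5-diprenyl-4,6-bis(trimethylsilyloxy)cyclohexa-1,4-diene carrying the (E)-4-methoxycinnamoyl group on the alkene carbon next to the acetal carbon; racemic, relative configuration undefined) | COC1(O[Si](C)(C)C)C(CC=C(C)C)=C(O[Si](C)(C)C)C(CC=C(C)C)C=C1C(=O)/C=C/c1ccc(OC)cc1 | intermediate
16 | (E)-4-methoxy-3',5'-diprenyl-2',4'-bis(trimethylsilyloxy)chalcone | COc1ccc(/C=C/C(=O)c2cc(CC=C(C)C)c(O[Si](C)(C)C)c(CC=C(C)C)c2O[Si](C)(C)C)cc1 | intermediate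
17 | (E)-2',4'-dihydroxy-4-methoxy-3',5'-diprenylchalcone | COc1ccc(/C=C/C(=O)c2cc(CC=C(C)C)c(O)c(CC=C(C)C)c2O)cc1 | intermediate
18 | (2S)-7-hydroxy-2-(4-methoxyphenyl)-6,8-bis(3-methylbut-2-en-1-yl)chroman-4-one, the target flavanone | COc1ccc([C@@H]2CC(=O)c3cc(CC=C(C)C)c(O)c(CC=C(C)C)c3O2)cc1 | target

**Step count**
Total steps: 8. Longest linear sequence: 6 steps (steps 1, 2, 3, 4, 7, 8 from methyl acetoacetate); the enynone branch (steps 5, 6) joins at step 7.

**Steps most likely to fail, with fallbacks**

Step 7. The cycloaddition may stall because the fully substituted ketene acetal terminus of 9 is crowded. It may also be diverted into conjugate addition at the styryl terminus of 14 or into oligomerization of the enynone before ring closure. The fallback leaves the de novo arene construction for classical arene chemistry and sets out from prenyl bromide 2. Commercially available 2',4'-dihydroxyacetophenone would be C-prenylated twice with 2 in cold aqueous KOH to give 1-[2,4-dihydroxy-3,5-bis(3-methylbut-2-en-1-yl)phenyl]ethanone F1, separated by chromatography from mono-C-prenylated and O-prenylated material. A Claisen–Schmidt condensation of F1 with 4-methoxybenzaldehyde (KOH, EtOH, 20 °C) would then give the chalcone, and the route is rejoined at 17.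

Step 8. Facial discrimination may be insufficient for a chalcone that has no extra activating group, and conversion may be slow because the 2'-hydroxyl is tied up in a hydrogen bond to the carbonyl. Configuration may also erode through reversible ring opening. The fallback sets out from 17 and replaces asymmetric catalysis by resolution. Cyclization with NaOAc in refluxing EtOH would give racemic 7-hydroxy-2-(4-methoxyphenyl)-6,8-bis(3-methylbut-2-en-1-yl)chroman-4-one F2. Preparative HPLC on a polysaccharide chiral stationary phase would deliver the 2S enantiomer, rejoining the route at 18, and the 2R enantiomer would be reopened with base and recycled.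

Step 4. γ-Deprotonation of the hindered, tetrasubstituted silyl enol ether 7 may be incomplete, and the labile ketene silyl acetal may be hydrolysed during isolation. The fallback sets out from keto ester 6 and bypasses 7 and 8. Direct double soft enolization with Me3SiOSO2CF3 (2.3 equiv) and Et3N in Et2O at 0 → 20 °C, followed by filtration under argon, would give the diene in one operation without a strong base, rejoining the route at 9. No compound outside the list is made on this way (F0).

**Further compounds**
F1 | step 7 | 1-[2,4-dihydroxy-3,5-bis(3-methylbut-2-en-1-yl)phenyl]ethanone | CC(=O)c1cc(CC=C(C)C)c(O)c(CC=C(C)C)c1O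
F2 | step 8 | racemic 7-hydroxy-2-(4-methoxyphenyl)-6,8-bis(3-methylbut-2-en-1-yl)chroman-4-one | COc1ccc(C2CC(=O)c3cc(CC=C(C)C)c(O)c(CC=C(C)C)c3O2)cc1
F0 | step 4 | none | none
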